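**Retrosynthetic overview**

1. Ring A is the dihydrofuran O1–C2–C3–C3a–C7a fused to the styryl-bearing benzo ring; ring B is the other dihydrofuran. The target 31 is the octabenzyl ether 30 after one Lewis-acid debenzylation.
2. Key disconnection: ring A by a three-component [4+1] annulation. The C3–aryl bond comes from the aryllithium of ring-B bromide 21 and the formyl carbon of aldehyde 10; the C2–C3 and C2–O1 bonds come from the chiral sulfonium benzylide 27 and the ortho-quinone methide released from the adduct by Boc transfer.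
3. Enabling feature: C3a of ring A lies between the two oxygen-bearing carbons C4 and C7a of a resorcinol ring, and C3 is a diarylmethine. The benzo ring therefore maps onto a 2,6-dioxygenated benzaldehyde (formyl C = C3; one ortho oxygen = O1 and the source of the ortho-quinone methide). The C3 aryl group is C6 of ring B's benzofuran, meta to both its oxygens and so a plain aryl–metal position. C2 carries a para-oxygenated phenyl ring, as a benzylide carbon should.
4. Ring B is made first, by known chemistry, from aldehyde 4, which also serves the ring-A partner: diaryl ketone 16, hydrazone 18, enantioselective rhodium-carbene 1,5 C–H insertion to the cis ring 20 (step 10) and acid epimerisation at C2 to the trans bromide 21 (step 11), whose C6 bromide is kept for step 13. The styrene arm enters the aldehyde partner by a Heck reaction (step 4).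
5. Order of ring formation: all benzene rings are bought; ring B dihydrofuran (step 10); ring A dihydrofuran last (step 13).

Key step: step 13

Assumption: Rh2(S-PTAD)4 and the (1R,4R,5R) sulfide 22 are written as the enantiomers that lead to (3S) in steps 10 and 13; where a first run shows the opposite sense of induction, Rh2(R-PTAD)4 or the (1S,4S,5S) sulfide (from (S)-limonene and sulfur) is used without other change.

**Route**

Step 1
Reactants: 1 4-bromo-2,6-difluorobenzaldehyde; 2 benzyl alcohol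
Product: 3 2,6-bis(benzyloxy)-4-bromobenzaldehyde
Conditions: BnOH (2.2 equiv), K2CO3, DMF, 70 °C
Reagents that add atoms: benzyl alcohol, OCc1ccccc1
Why: Twofold SNAr; both fluorides are ortho to the formyl group and should be displaced far faster than the para bromide, a poorer leaving group in addition–elimination.

Step 2
Reactants: 3 2,6-bis(benzyloxy)-4-bromobenzaldehyde
Product: 4 2-(benzyloxy)-4-bromo-6-hydroxybenzaldehyde
Conditions: MgBr2·OEt2 (1.1 equiv), toluene/Et2O, reflux; aq. HCl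
Reagents that add atoms: none
Why: Chelation-controlled ether cleavage; magnesium held between the formyl oxygen and one ortho ether oxygen activates that O–benzyl bond towards bromide, and the phenoxide chelate formed after the first cleavage should protect the second ether.

Step 3
Reactants: 5 2,4-bis(benzyloxy)benzaldehyde; 6 methyltriphenylphosphonium bromide
Product: 7 2,4-bis(benzyloxy)-1-ethenylbenzene
Conditions: Ph3PCH3Br, KOtBu, THF, 0 °C → rt
Reagents that add atoms: methyltriphenylphosphonium bromide, C[P+](c1ccccc1)(c1ccccc1)c1ccccc1.[Br-]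
Why: Wittig methylenation of an aromatic aldehyde.

Step 4
Reactants: 4 2-(benzyloxy)-4-bromo-6-hydroxybenzaldehyde; 7 2,4-bis(benzyloxy)-1-ethenylbenzene
Product: 8 2-(benzyloxy)-4-{(E)-2-[2,4-bis(benzyloxy)phenyl]ethenyl}-6-hydroxybenzaldehyde
Conditions: Pd(OAc)2 (cat.), P(o-tol)3 (cat.), Et3N, DMF, 100 °C
Reagents that add atoms: none
Why: Mizoroki–Heck reaction of an aryl bromide activated by the para formyl group; syn insertion and syn β-hydride elimination should give the (E)-stilbene, and the chelated phenol is tolerated.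

Step 5
Reactants: 8 2-(benzyloxy)-4-{(E)-2-[2,4-bis(benzyloxy)phenyl]ethenyl}-6-hydroxybenzaldehyde; 9 di-tert-butyl dicarbonate
Product: 10 tert-butyl {3-(benzyloxy)-5-[(E)-2-[2,4-bis(benzyloxy)phenyl]ethenyl]-2-formylphenyl} carbonate
Conditions: Boc2O, iPr2NEt, DMAP (cat.), CH2Cl2, 0 °C → rt
Reagents that add atoms: di-tert-butyl dicarbonate, CC(C)(C)OC(=O)OC(=O)OC(C)(C)C
Why: DMAP-catalysed O-acylation of the hydrogen-bonded phenol installs the aryl carbonate that serves as the latent leaving group of step 13.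

Step 6
Reactants: 4 2-(benzyloxy)-4-bromo-6-hydroxybenzaldehyde; 11 4-(benzyloxy)benzyl bromide
Product: 12 2-(benzyloxy)-6-{[4-(benzyloxy)phenyl]methoxy}-4-bromobenzaldehyde
Conditions: K2CO3, DMF, rt
Reagents that add atoms: 4-(benzyloxy)benzyl bromide, BrCc1ccc(OCc2ccccc2)cc1
Why: Williamson etherification of the phenol with a reactive benzylic bromide; the new OCH2Ar group carries the carbon that becomes C2 of ring B.

Step 7
Reactants: 13 1,3-bis(benzyloxy)-5-bromobenzene; 12 2-(benzyloxy)-6-{[4-(benzyloxy)phenyl]methoxy}-4-bromobenzaldehyde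
Product: 15 [2-(benzyloxy)-6-{[4-(benzyloxy)phenyl]methoxy}-4-bromophenyl][3,5-bis(benzyloxy)phenyl]methanol (racemic), via aryllithium 14 (not isolated)
Conditions: n-BuLi, THF, −78 °C; then 12, −78 °C; aq. NH4Cl
Reagents that add atoms: none
Why: Bromine–lithium exchange and 1,2-addition of the aryllithium to the aldehyde, which at −78 °C should be much faster than exchange with the aryl bromide of 12; the carbinol centre is removed in step 8.

Step 8
Reactants: 15 diarylmethanol
Product: 16 [2-(benzyloxy)-6-{[4-(benzyloxy)phenyl]methoxy}-4-bromophenyl][3,5-bis(benzyloxy)phenyl]methanone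
Conditions: Dess–Martin periodinane, NaHCO3, CH2Cl2, 0 °C → rt
Reagents that add atoms: none
Why: Dess–Martin oxidation of a hindered diarylmethanol to the benzophenone under buffered, non-acidic conditions that leave the benzylic ethers untouched.

Step 9
Reactants: 16 diaryl ketone; 17 hydrazine monohydrate
Product: 18 hydrazone of 16 (both C=N geometries)
Conditions: N2H4·H2O (excess), AcOH (cat.), n-BuOH, reflux
Reagents that add atoms: hydrazine monohydrate, NN.O
Why: Acid-catalysed condensation of a hindered benzophenone with excess hydrazine, which suppresses azine formation; without strong base no Wolff–Kishner reduction should follow.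

Step 10
Reactants: 18 hydrazone of 16
Product: 20 (2R,3S)-4-(benzyloxy)-2-[4-(benzyloxy)phenyl]-3-[3,5-bis(benzyloxy)phenyl]-6-bromo-2,3-dihydro-1-benzofuran (cis), via diaryldiazomethane 19 (not isolated)
Conditions: MnO2, CH2Cl2, 0 °C; filter; Rh2(S-PTAD)4 (1 mol %), CH2Cl2, 0 °C → rt
Reagents that add atoms: none
Why: Oxidation of the hydrazone to the diaryldiazomethane and enantioselective rhodium-carbene 1,5 C–H insertion of the donor/donor carbene into the ether CH2 group; the concerted insertion sets C2 and C3 together as the cis ring, the chiral carboxylate ligands select the carbene face (3S), and the more hydridic 4-alkoxybenzylic C–H bond should be preferred over that of the neighbouring plain benzyl ether.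

Step 11
Reactants: 20 cis ring-B bromide
Product: 21 (2S,3S)-4-(benzyloxy)-2-[4-(benzyloxy)phenyl]-3-[3,5-bis(benzyloxy)phenyl]-6-bromo-2,3-dihydro-1-benzofuran (trans)
Conditions: TFA, CH2Cl2, 0 °C
Reagents that add atoms: none
Why: Acid-promoted epimerisation at C2; protonation of O1 opens the O1–C2 bond reversibly to the 4-(benzyloxy)benzylic cation, and reclosure under thermodynamic control should give the trans ring, while C3, which is not ionised, keeps its (S) configuration and the plain aryl benzyl ethers survive cold TFA.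

Step 12
Reactants: 22 (1R,4R,5R)-isothiocineole; 11 4-(benzyloxy)benzyl bromide; 23 lithium trifluoromethanesulfonate
Product: 24 (1R,4R,5R)-6-{[4-(benzyloxy)phenyl]methyl}-4,7,7-trimethyl-6-thiabicyclo[3.2.1]octan-6-ium trifluoromethanesulfonate
Conditions: LiOTf, CH2Cl2/H2O, rt
Reagents that add atoms: lithium trifluoromethanesulfonate, [Li+].[O-]S(=O)(=O)C(F)(F)F
Why: S-alkylation of the sulfide with exchange of bromide for non-nucleophilic triflate in the two-phase system, which blocks the reverse reaction; alkylation on the less hindered exo lone pair should give one sulfonium diastereomer.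

Step 13
Reactants: 21 ring-B bromide; 10 tert-butyl {3-(benzyloxy)-5-[(E)-2-[2,4-bis(benzyloxy)phenyl]ethenyl]-2-formylphenyl} carbonate; 24 sulfonium triflate
Product: 30 (2S,3S)-4-(benzyloxy)-2-[4-(benzyloxy)phenyl]-3-{(2S,3S)-4-(benzyloxy)-2-[4-(benzyloxy)phenyl]-3-[3,5-bis(benzyloxy)phenyl]-2,3-dihydro-1-benzofuran-6-yl}-6-{(E)-2-[2,4-bis(benzyloxy)phenyl]ethenyl}-2,3-dihydro-1-benzofuran, via aryllithium 25 (not isolated), via lithium phenoxide carbonate 26 (not isolated), via sulfonium ylide 27 (not isolated), via ortho-quinone methide 28 (not isolated), via betaine 29 (not isolated)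
Conditions: n-BuLi, THF, −78 °C; then 10, −78 °C; then 27 (excess; from 24, LiHMDS, THF, −78 °C); then MgBr2·OEt2, −78 → 0 °C
Reagents that add atoms: sulfonium triflate 24, C[C@@H]1CC[C@@H]2C[C@H]1[S@@+](Cc1ccc(OCc3ccccc3)cc1)C2(C)C.[O-]S(=O)(=O)C(F)(F)F
Why: Proposed new method: 25 adds to the formyl group of 10 and 1,5-transfer of the Boc group from the phenol oxygen to the new alkoxide oxygen gives 26, whose magnesium phenoxide expels tert-butyl carbonate and releases ortho-quinone methide 28 at low concentration; benzylide 27 adds to the exocyclic carbon of 28 (C2–C3 bond, driven by rearomatisation) to give betaine 29, and the phenoxide displaces the sulfide from the benzylic sulfonium carbon with inversion (C2–O1 bond). The closest known reaction types are the Boc-transfer generation of ortho-quinone methides from O-Boc salicylaldehydes with capture by a second carbon nucleophile, the [4+1] annulation of ortho-quinone methides with sulfonium ylides to trans-2,3-dihydrobenzofurans, and asymmetric epoxidations with benzylides of this sulfide; new are their merger in one flask and the use of a chiral semi-stabilised benzylide on an ortho-quinone methide. Ring A closes in a 5-exo-tet O-alkylation, a formal [4+1] annulation that completes the carbon skeleton of the target from three fragments. C3 is set in the C–C bond-forming step by the chiral sulfide, which exposes one face of the ylide carbon and favours the approach that keeps the ylide aryl group anti to the C3 aryl group; C2 follows from the same ylide face through the inverting displacement, which should give the trans (2S,3S) ring. The step needs attack of 25 on the formyl group and not on the carbonate (secured at −78 °C by the higher electrophilicity of the aldehyde), capture of 28 by the ylide before it condenses with itself or is attacked at the remote stilbene (secured by slow release in the presence of excess ylide, which does not add to unactivated alkenes), and reagent control at C3, which the stereocentres of ring B, one arene away, should neither help nor hinder.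

Step 14
Reactants: 30 octabenzyl ether
Product: 31 4-[(E)-2-{(2S,3S)-3-[(2S,3S)-3-(3,5-dihydroxyphenyl)-4-hydroxy-2-(4-hydroxyphenyl)-2,3-dihydro-1-benzofuran-6-yl]-4-hydroxy-2-(4-hydroxyphenyl)-2,3-dihydro-1-benzofuran-6-yl}ethenyl]benzene-1,3-diol
Conditions: BCl3, pentamethylbenzene, CH2Cl2, −78 °C; MeOH quench
Reagents that add atoms: none
Why: Lewis-acid cleavage of aryl benzyl ethers at low temperature with pentamethylbenzene as a non-basic benzyl cation scavenger; no hydrogenation is involved, so the stilbene survives, and the trans-dihydrobenzofurans, the thermodynamically preferred isomers, should persist.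

**Compound list**

1 | 4-bromo-2,6-difluorobenzaldehyde | O=Cc1c(F)cc(Br)cc1F | starting material
2 | benzyl alcohol | OCc1ccccc1 | starting material
3 | 2,6-bis(benzyloxy)-4-bromobenzaldehyde | O=Cc1c(OCc2ccccc2)cc(Br)cc1OCc1ccccc1 | intermediate
4 | 2-(benzyloxy)-4-bromo-6-hydroxybenzaldehyde | O=Cc1c(O)cc(Br)cc1OCc1ccccc1 | intermediate
5 | 2,4-bis(benzyloxy)benzaldehyde | O=Cc1ccc(OCc2ccccc2)cc1OCc1ccccc1 | starting material
6 | methyltriphenylphosphonium bromide | C[P+](c1ccccc1)(c1ccccc1)c1ccccc1.[Br-] | starting material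
7 | 2,4-bis(benzyloxy)-1-ethenylbenzene | C=Cc1ccc(OCc2ccccc2)cc1OCc1ccccc1 | intermediate
8 | 2-(benzyloxy)-4-{(E)-2-[2,4-bis(benzyloxy)phenyl]ethenyl}-6-hydroxybenzaldehyde | O=Cc1c(O)cc(/C=C/c2ccc(OCc3ccccc3)cc2OCc2ccccc2)cc1OCc1ccccc1 | intermediate
9 | di-tert-butyl dicarbonate | CC(C)(C)OC(=O)OC(=O)OC(C)(C)C | starting material
10 | tert-butyl {3-(benzyloxy)-5-[(E)-2-[2,4-bis(benzyloxy)phenyl]ethenyl]-2-formylphenyl} carbonate | O=Cc1c(OC(=O)OC(C)(C)C)cc(/C=C/c2ccc(OCc3ccccc3)cc2OCc2ccccc2)cc1OCc1ccccc1 | intermediate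
11 | 4-(benzyloxy)benzyl bromide | BrCc1ccc(OCc2ccccc2)cc1 | starting material
12 | 2-(benzyloxy)-6-{[4-(benzyloxy)phenyl]methoxy}-4-bromobenzaldehyde | O=Cc1c(OCc2ccc(OCc3ccccc3)cc2)cc(Br)cc1OCc1ccccc1 | intermediate
13 | 1,3-bis(benzyloxy)-5-bromobenzene | Brc1cc(OCc2ccccc2)cc(OCc2ccccc2)c1 | starting material
14 | [3,5-bis(benzyloxy)phenyl]lithium | [Li]c1cc(OCc2ccccc2)cc(OCc2ccccc2)c1 | intermediate
15 | [2-(benzyloxy)-6-{[4-(benzyloxy)phenyl]methoxy}-4-bromophenyl][3,5-bis(benzyloxy)phenyl]methanol (racemic) | OC(c1cc(OCc2ccccc2)cc(OCc2ccccc2)c1)c1c(OCc2ccc(OCc3ccccc3)cc2)cc(Br)cc1OCc1ccccc1 | intermediate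
16 | [2-(benzyloxy)-6-{[4-(benzyloxy)phenyl]methoxy}-4-bromophenyl][3,5-bis(benzyloxy)phenyl]methanone | O=C(c1cc(OCc2ccccc2)cc(OCc2ccccc2)c1)c1c(OCc2ccc(OCc3ccccc3)cc2)cc(Br)cc1OCc1ccccc1 | intermediate
17 | hydrazine monohydrate | NN.O | starting material
18 | hydrazone of 16 (both C=N geometries) | NN=C(c1cc(OCc2ccccc2)cc(OCc2ccccc2)c1)c1c(OCc2ccc(OCc3ccccc3)cc2)cc(Br)cc1OCc1ccccc1 | intermediate
19 | 1-(benzyloxy)-3-{[4-(benzyloxy)phenyl]methoxy}-2-{[3,5-bis(benzyloxy)phenyl](diazo)methyl}-5-bromobenzene | [N-]=[N+]=C(c1cc(OCc2ccccc2)cc(OCc2ccccc2)c1)c1c(OCc2ccc(OCc3ccccc3)cc2)cc(Br)cc1OCc1ccccc1 | intermediate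
20 | (2R,3S)-4-(benzyloxy)-2-[4-(benzyloxy)phenyl]-3-[3,5-bis(benzyloxy)phenyl]-6-bromo-2,3-dihydro-1-benzofuran (cis) | Brc1cc(OCc2ccccc2)c2c(c1)O[C@@H](c1ccc(OCc3ccccc3)cc1)[C@H]2c1cc(OCc2ccccc2)cc(OCc2ccccc2)c1 | intermediate
21 | (2S,3S)-4-(benzyloxy)-2-[4-(benzyloxy)phenyl]-3-[3,5-bis(benzyloxy)phenyl]-6-bromo-2,3-dihydro-1-benzofuran (trans) | Brc1cc(OCc2ccccc2)c2c(c1)O[C@H](c1ccc(OCc3ccccc3)cc1)[C@H]2c1cc(OCc2ccccc2)cc(OCc2ccccc2)c1 | intermediate
22 | (1R,4R,5R)-isothiocineole [(1R,4R,5R)-4,7,7-trimethyl-6-thiabicyclo[3.2.1]octane] | C[C@@H]1CC[C@@H]2C[C@H]1SC2(C)C | starting material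
23 | lithium trifluoromethanesulfonate | [Li+].[O-]S(=O)(=O)C(F)(F)F | starting material
24 | (1R,4R,5R)-6-{[4-(benzyloxy)phenyl]methyl}-4,7,7-trimethyl-6-thiabicyclo[3.2.1]octan-6-ium trifluoromethanesulfonate (benzyl group on the exo lone pair of sulfur) | C[C@@H]1CC[C@@H]2C[C@H]1[S@@+](Cc1ccc(OCc3ccccc3)cc1)C2(C)C.[O-]S(=O)(=O)C(F)(F)F | intermediate
25 | {(2S,3S)-4-(benzyloxy)-2-[4-(benzyloxy)phenyl]-3-[3,5-bis(benzyloxy)phenyl]-2,3-dihydro-1-benzofuran-6-yl}lithium | [Li]c1cc(OCc2ccccc2)c2c(c1)O[C@H](c1ccc(OCc3ccccc3)cc1)[C@H]2c1cc(OCc2ccccc2)cc(OCc2ccccc2)c1 | intermediate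
26 | lithium phenoxide carbonate from 25 and 10 after Boc transfer (both configurations at the carbinol carbon) | [Li+].[O-]c1cc(/C=C/c2ccc(OCc3ccccc3)cc2OCc2ccccc2)cc(OCc2ccccc2)c1C(OC(=O)OC(C)(C)C)c1cc(OCc2ccccc2)c2c(c1)O[C@H](c1ccc(OCc3ccccc3)cc1)[C@H]2c1cc(OCc2ccccc2)cc(OCc2ccccc2)c1 | intermediate
27 | sulfonium [4-(benzyloxy)phenyl]methylide derived from 24 | C[C@@H]1CC[C@@H]2C[C@H]1[S@@+]([CH-]c1ccc(OCc3ccccc3)cc1)C2(C)C | intermediate
28 | (6Z)-5-(benzyloxy)-3-{(E)-2-[2,4-bis(benzyloxy)phenyl]ethenyl}-6-[(ring-B benzofuran-6-yl)methylidene]cyclohexa-2,4-dien-1-one, ring B as in 21 (aryl group syn to the carbonyl group, expected geometry) | O=C1C=C(/C=C/c2ccc(OCc3ccccc3)cc2OCc2ccccc2)C=C(OCc2ccccc2)/C1=C/c1cc(OCc2ccccc2)c2c(c1)O[C@H](c1ccc(OCc3ccccc3)cc1)[C@H]2c1cc(OCc2ccccc2)cc(OCc2ccccc2)c1 | intermediate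
29 | betaine from 27 and 28: (1R,2S)-configured sulfonium phenoxide zwitterion (carbon 1 on sulfur) | C[C@@H]1CC[C@@H]2C[C@H]1[S@@+]([C@@H](c1ccc(OCc3ccccc3)cc1)[C@@H](c1cc(OCc3ccccc3)c3c(c1)O[C@H](c1ccc(OCc4ccccc4)cc1)[C@H]3c1cc(OCc3ccccc3)cc(OCc3ccccc3)c1)c1c([O-])cc(/C=C/c3ccc(OCc4ccccc4)cc3OCc3ccccc3)cc1OCc1ccccc1)C2(C)C | intermediate
30 | octabenzyl ether of the target, (2S,3S) in both dihydrobenzofurans (full name in step 13) | c1ccccc1COc1ccc([C@H]2Oc3cc(/C=C/c4ccc(OCc5ccccc5)cc4OCc4ccccc4)cc(OCc4ccccc4)c3[C@@H]2c2cc(OCc4ccccc4)c3c(c2)O[C@H](c2ccc(OCc4ccccc4)cc2)[C@H]3c2cc(OCc3ccccc3)cc(OCc3ccccc3)c2)cc1 | intermediate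
31 | CNP0186204.1 (full name in step 14) | Oc1ccc([C@H]2Oc3cc(/C=C/c4ccc(O)cc4O)cc(O)c3[C@@H]2c2cc(O)c3c(c2)O[C@H](c2ccc(O)cc2)[C@H]3c2cc(O)cc(O)c2)cc1 | target

**Step count and risks**

Total step count: 14. Longest linear sequence: 10 steps (1, 2, 6, 7, 8, 9, 10, 11, 13, 14).

Steps most likely to fail:

1. Step 13 (key step, proposed method). The ylide may add to both faces of the exocyclic carbon of 28 without enough reagent control, so that C3 is not set. Aryllithium 25 may also attack the carbonate instead of the formyl group, or 28 may condense with itself before it is captured. The fallback uses the known chemistry of steps 6 to 10 on ring A: enantioselective rhodium-catalysed 1,5 C–H insertion of a diaryl carbene into a benzylic ether C–H bond, followed by acid-promoted epimerisation at C2. It sets out from 8 and 21 and comes back to the route at 31. Phenol 8 is alkylated with 11 (K2CO3, DMF) to 2-(benzyloxy)-6-{[4-(benzyloxy)phenyl]methoxy}-4-{(E)-2-[2,4-bis(benzyloxy)phenyl]ethenyl}benzaldehyde F1. Aryllithium 25 (from 21, n-BuLi, THF, −78 °C) adds to it to give the diarylmethanol F2 as both carbinol epimers, and Dess–Martin periodinane oxidises this to the diaryl ketone F3. Hydrazine hydrate (n-BuOH, AcOH, reflux) gives the hydrazone F4, and MnO2 (CH2Cl2) the diaryldiazomethane F5. Rh2(S-PTAD)4 or its enantiomer (cat.), whichever delivers (3S), should then insert the carbene into the ArCH2–O bond and give the cis-(2R,3S) octabenzyl ether F6. The more hydridic 4-alkoxybenzylic C–H bond should be preferred over that of the neighbouring plain benzyl ether, and the regioisomer from the latter would be removed by chromatography. F6 is submitted to the conditions of step 14, where the Lewis acid should open the C2–O1 bond reversibly through the 4-oxybenzylic cation and let the ring close again to the preferred trans isomer, so that 31 results.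

2. Step 10. The carbene may insert into the C–H bond of the neighbouring plain benzyl ether instead of the 4-alkoxybenzylic one (poor site selectivity), which would give the regioisomeric 2-phenyl ring. The fallback makes the two ether groups identical, so that insertion at either site gives the same product, and pays for this with one more step; it sets out from 1 and 13 and comes back at 21. Aldehyde 1 and commercial 4-(benzyloxy)benzyl alcohol (K2CO3, DMF, 70 °C) give 2,6-bis{[4-(benzyloxy)phenyl]methoxy}-4-bromobenzaldehyde F7. Aryllithium 14 (from 13, n-BuLi, THF, −78 °C) adds to give the racemic diarylmethanol F8, which is oxidised (Dess–Martin periodinane) to the diaryl ketone F9 and condensed with hydrazine to the hydrazone F10. MnO2 gives the diaryldiazomethane F11, and the rhodium catalyst the cis-(2R,3S)-dihydrobenzofuran bromide F12, which carries a 4-(benzyloxy)benzyl ether on the C4 oxygen. Trifluoroacetic acid with pentamethylbenzene as cation scavenger (CH2Cl2, 0 °C) should epimerise C2 and at the same time cleave this acid-labile ether to the trans-(2S,3S) phenol F13, and benzyl bromide with K2CO3 (DMF) then gives 21.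

3. Step 14. The Lewis acid may act on the styrene arm (protonation or benzylation of the electron-rich 2,4-dioxygenated stilbene, E/Z isomerisation), or cleavage of eight ethers may stay incomplete. The fallback removes the benzyl groups before the stilbene exists and ends with a fluoride deprotection; it sets out from 4, 21 and 24 and comes back at 31. Phenol 4 is acylated with 9 (iPr2NEt, DMAP, CH2Cl2) to tert-butyl [3-(benzyloxy)-5-bromo-2-formylphenyl] carbonate F14. Under the conditions of step 13, 25 (from 21), aldehyde F14 and ylide 27 (from 24) should give the hexabenzyl ring-A bromide F15. BCl3 and pentamethylbenzene (CH2Cl2, −78 °C) convert it to the hexaphenol bromide F16, and TBSCl and imidazole (DMF) to the hexakis(tert-butyldimethylsilyl) ether F17. In parallel, commercial 2,4-dihydroxybenzaldehyde is silylated (TBSCl, imidazole) to 2,4-bis(tert-butyldimethylsilyloxy)benzaldehyde F18 and methylenated (Ph3PCH3Br, KOtBu) to 2,4-bis(tert-butyldimethylsilyloxy)-1-ethenylbenzene F19. A Heck reaction of F17 with F19 (Pd(OAc)2, P(o-tol)3, Et3N, DMF, 100 °C) should give the octakis(tert-butyldimethylsilyl) ether of the target F20, and buffered fluoride (TBAF, AcOH, THF, 0 °C) then frees 31.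

**Further compounds**

F1 | step 13 | 2-(benzyloxy)-6-{[4-(benzyloxy)phenyl]methoxy}-4-{(E)-2-[2,4-bis(benzyloxy)phenyl]ethenyl}benzaldehyde | O=Cc1c(OCc2ccc(OCc3ccccc3)cc2)cc(/C=C/c2ccc(OCc3ccccc3)cc2OCc2ccccc2)cc1OCc1ccccc1
F2 | step 13 | diarylmethanol from 25 and F1 (both carbinol epimers) | OC(c1cc(OCc2ccccc2)c2c(c1)O[C@H](c1ccc(OCc3ccccc3)cc1)[C@H]2c1cc(OCc2ccccc2)cc(OCc2ccccc2)c1)c1c(OCc2ccc(OCc3ccccc3)cc2)cc(/C=C/c2ccc(OCc3ccccc3)cc2OCc2ccccc2)cc1OCc1ccccc1
F3 | step 13 | diaryl ketone from F2 | O=C(c1cc(OCc2ccccc2)c2c(c1)O[C@H](c1ccc(OCc3ccccc3)cc1)[C@H]2c1cc(OCc2ccccc2)cc(OCc2ccccc2)c1)c1c(OCc2ccc(OCc3ccccc3)cc2)cc(/C=C/c2ccc(OCc3ccccc3)cc2OCc2ccccc2)cc1OCc1ccccc1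
F4 | step 13 | hydrazone of F3 | NN=C(c1cc(OCc2ccccc2)c2c(c1)O[C@H](c1ccc(OCc3ccccc3)cc1)[C@H]2c1cc(OCc2ccccc2)cc(OCc2ccccc2)c1)c1c(OCc2ccc(OCc3ccccc3)cc2)cc(/C=C/c2ccc(OCc3ccccc3)cc2OCc2ccccc2)cc1OCc1ccccc1
F5 | step 13 | diaryldiazomethane from F4 | [N-]=[N+]=C(c1cc(OCc2ccccc2)c2c(c1)O[C@H](c1ccc(OCc3ccccc3)cc1)[C@H]2c1cc(OCc2ccccc2)cc(OCc2ccccc2)c1)c1c(OCc2ccc(OCc3ccccc3)cc2)cc(/C=C/c2ccc(OCc3ccccc3)cc2OCc2ccccc2)cc1OCc1ccccc1
F6 | step 13 | cis-(2R,3S) ring-A isomer of octabenzyl ether 30 | c1ccccc1COc1ccc([C@@H]2Oc3cc(/C=C/c4ccc(OCc5ccccc5)cc4OCc4ccccc4)cc(OCc4ccccc4)c3[C@@H]2c2cc(OCc4ccccc4)c3c(c2)O[C@H](c2ccc(OCc4ccccc4)cc2)[C@H]3c2cc(OCc3ccccc3)cc(OCc3ccccc3)c2)cc1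
F7 | step 10 | 2,6-bis{[4-(benzyloxy)phenyl]methoxy}-4-bromobenzaldehyde | O=Cc1c(OCc2ccc(OCc3ccccc3)cc2)cc(Br)cc1OCc1ccc(OCc2ccccc2)cc1
F8 | step 10 | racemic diarylmethanol from 14 and F7 | OC(c1cc(OCc2ccccc2)cc(OCc2ccccc2)c1)c1c(OCc2ccc(OCc3ccccc3)cc2)cc(Br)cc1OCc1ccc(OCc2ccccc2)cc1
F9 | step 10 | diaryl ketone from F8 | O=C(c1cc(OCc2ccccc2)cc(OCc2ccccc2)c1)c1c(OCc2ccc(OCc3ccccc3)cc2)cc(Br)cc1OCc1ccc(OCc2ccccc2)cc1
F10 | step 10 | hydrazone of F9 | NN=C(c1cc(OCc2ccccc2)cc(OCc2ccccc2)c1)c1c(OCc2ccc(OCc3ccccc3)cc2)cc(Br)cc1OCc1ccc(OCc2ccccc2)cc1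
F11 | step 10 | diaryldiazomethane from F10 | [N-]=[N+]=C(c1cc(OCc2ccccc2)cc(OCc2ccccc2)c1)c1c(OCc2ccc(OCc3ccccc3)cc2)cc(Br)cc1OCc1ccc(OCc2ccccc2)cc1
F12 | step 10 | (2R,3S)-2-[4-(benzyloxy)phenyl]-4-{[4-(benzyloxy)phenyl]methoxy}-3-[3,5-bis(benzyloxy)phenyl]-6-bromo-2,3-dihydro-1-benzofuran (cis) | Brc1cc(OCc2ccc(OCc3ccccc3)cc2)c2c(c1)O[C@@H](c1ccc(OCc3ccccc3)cc1)[C@H]2c1cc(OCc2ccccc2)cc(OCc2ccccc2)c1
F13 | step 10 | (2S,3S)-2-[4-(benzyloxy)phenyl]-3-[3,5-bis(benzyloxy)phenyl]-6-bromo-2,3-dihydro-1-benzofuran-4-ol (trans) | Brc1cc(O)c2c(c1)O[C@H](c1ccc(OCc3ccccc3)cc1)[C@H]2c1cc(OCc2ccccc2)cc(OCc2ccccc2)c1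
F14 | step 14 | tert-butyl [3-(benzyloxy)-5-bromo-2-formylphenyl] carbonate | O=Cc1c(OC(=O)OC(C)(C)C)cc(Br)cc1OCc1ccccc1
F15 | step 14 | hexabenzyl ring-A bromide (30 with Br in place of the styryl group) | c1ccccc1COc1ccc([C@H]2Oc3cc(Br)cc(OCc4ccccc4)c3[C@@H]2c2cc(OCc4ccccc4)c3c(c2)O[C@H](c2ccc(OCc4ccccc4)cc2)[C@H]3c2cc(OCc3ccccc3)cc(OCc3ccccc3)c2)cc1
F16 | step 14 | hexaphenol bromide | Oc1ccc([C@H]2Oc3cc(Br)cc(O)c3[C@@H]2c2cc(O)c3c(c2)O[C@H](c2ccc(O)cc2)[C@H]3c2cc(O)cc(O)c2)cc1
F17 | step 14 | hexakis(tert-butyldimethylsilyl) ether of F16 | CC(C)(C)[Si](C)(C)Oc1ccc([C@H]2Oc3cc(Br)cc(O[Si](C)(C)C(C)(C)C)c3[C@@H]2c2cc(O[Si](C)(C)C(C)(C)C)c3c(c2)O[C@H](c2ccc(O[Si](C)(C)C(C)(C)C)cc2)[C@H]3c2cc(O[Si](C)(C)C(C)(C)C)cc(O[Si](C)(C)C(C)(C)C)c2)cc1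
F18 | step 14 | 2,4-bis(tert-butyldimethylsilyloxy)benzaldehyde | O=Cc1ccc(O[Si](C)(C)C(C)(C)C)cc1O[Si](C)(C)C(C)(C)C
F19 | step 14 | 2,4-bis(tert-butyldimethylsilyloxy)-1-ethenylbenzene | C=Cc1ccc(O[Si](C)(C)C(C)(C)C)cc1O[Si](C)(C)C(C)(C)C
F20 | step 14 | octakis(tert-butyldimethylsilyl) ether of the target | CC(C)(C)[Si](C)(C)Oc1ccc([C@H]2Oc3cc(/C=C/c4ccc(O[Si](C)(C)C(C)(C)C)cc4O[Si](C)(C)C(C)(C)C)cc(O[Si](C)(C)C(C)(C)C)c3[C@@H]2c2cc(O[Si](C)(C)C(C)(C)C)c3c(c2)O[C@H](c2ccc(O[Si](C)(C)C(C)(C)C)cc2)[C@H]3c2cc(O[Si](C)(C)C(C)(C)C)cc(O[Si](C)(C)C(C)(C)C)c2)cc1
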